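The two flavan units are both (2R,3R) and differ only at C4. One monomer, tetra-O-benzylteracacidin 18, therefore serves twice: its C4 cation is captured on the β face by the 4α-OH of a second molecule. Everything rests on cutting ring C of 18 at O1–C8a and C4–C4a. This leaves O1–C2–C3–C4 as an intact aldol-derived chain (aldehyde 14). Ring A becomes a 1,2-dipole, a 2-fluoroaryllithium with lithium at C4a and fluorine at C8a beside the C8 oxygen. In one flask C4a adds to the aldehyde, setting C4, and the fluoride-unmasked O1 alkoxide displaces fluorine. The C2–O1 bond is never broken, which protects the fragile 2,3-cis relationship.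

Key step: step 8

Remark: flavan numbering (O1, C2-C4, C4a, C5-C8, C8a; rings A, B, C) is used for all intermediates, α is the face of ring C that bears the 2-aryl group, and compounds 1, 4, 5 and 8 are taken as commercial.

Step 1
Reactants: 1 3-fluorocatechol
Product: 2 1,2-bis(benzyloxy)-3-fluorobenzene
Conditions: BnBr, K2CO3, DMF, 60 °C
Reagents that add atoms: benzyl bromide, BrCc1ccccc1
Why: Williamson ether synthesis on both phenols; benzyl ethers withstand the organolithium, fluoride and triflic anhydride steps and all leave together in step 10.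

Step 2
Reactants: 2 1,2-bis(benzyloxy)-3-fluorobenzene
Product: 3 1,2-bis(benzyloxy)-4-bromo-3-fluorobenzene
Conditions: NBS, MeCN, 0 °C to rt, dark
Reagents that add atoms: N-bromosuccinimide, O=C1CCC(=O)N1Br
Why: Electrophilic aromatic bromination should go para to the C1 benzyloxy group and ortho to fluorine, because the doubly flanked C2 benzyloxy group is twisted out of conjugation, so that bromine marks the future C4a directly beside the fluorine-bearing future C8a.

Step 3
Reactants: 4 (S)-4-benzyloxazolidin-2-one; 5 (benzyloxy)acetyl chloride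
Product: 7 (S)-4-benzyl-3-[(benzyloxy)acetyl]oxazolidin-2-one, via N-lithio oxazolidinone 6 (not isolated)
Conditions: n-BuLi, THF, −78 °C; then 5, −78 to 0 °C
Reagents that add atoms: none
Why: N-acylation of the lithiated oxazolidinone with the acid chloride attaches the auxiliary needed for the glycolate aldol reaction.

Step 4
Reactants: 7 (S)-4-benzyl-3-[(benzyloxy)acetyl]oxazolidin-2-one; 8 4-(benzyloxy)benzaldehyde
Product: 11 (S)-4-benzyl-3-{(2S,3R)-2-(benzyloxy)-3-[4-(benzyloxy)phenyl]-3-hydroxypropanoyl}oxazolidin-2-one, via Z boron enolate 9 (not isolated), via boron aldolate 10 (not isolated)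
Conditions: Bu2BOTf, Et3N, CH2Cl2, −78 to 0 °C; 8, −78 to 0 °C; then pH 7 buffer, MeOH, H2O2, 0 °C
Reagents that add atoms: none
Why: Evans syn aldol reaction: the Z boron enolate 9 reacts through a Zimmerman-Traxler chair on the face remote from the benzyl group of the (S)-auxiliary, which sets the future C3 (2S here) and C2 (3R here) as the syn pair that maps onto the 2,3-cis flavan, with O3 already benzylated and O1 free.

Step 5
Reactants: 11 syn aldol adduct
Product: 12 (S)-4-benzyl-3-{(2S,3R)-2-(benzyloxy)-3-[4-(benzyloxy)phenyl]-3-(triethylsilyloxy)propanoyl}oxazolidin-2-one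
Conditions: TESOTf, 2,6-lutidine, CH2Cl2, −78 to 0 °C
Reagents that add atoms: triethylsilyl trifluoromethanesulfonate, CC[Si](CC)(CC)OS(=O)(=O)C(F)(F)F
Why: Silylation of the benzylic hydroxyl (silyl ether protection) blocks retro-aldol cleavage and masks the future O1 with a group that fluoride removes on demand in step 8.

Step 6
Reactants: 12 silylated aldol adduct
Product: 13 (2R,3R)-2-(benzyloxy)-3-[4-(benzyloxy)phenyl]-3-(triethylsilyloxy)propan-1-ol
Conditions: LiBH4, THF, 0 °C to rt
Reagents that add atoms: none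
Why: Reductive cleavage of the N-acyloxazolidinone with LiBH4 gives the primary alcohol and returns the auxiliary, and it touches neither stereocenter nor the silyl and benzyl ethers.

Step 7
Reactants: 13 primary alcohol
Product: 14 (2S,3R)-2-(benzyloxy)-3-[4-(benzyloxy)phenyl]-3-(triethylsilyloxy)propanal
Conditions: TEMPO (cat.), PhI(OAc)2, CH2Cl2, rt
Reagents that add atoms: none
Why: TEMPO/oxoammonium oxidation of the primary alcohol stops at the aldehyde under almost neutral conditions, so that the α-benzyloxy stereocenter should not epimerise and the β-silyloxy group should not be eliminated.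

Step 8
Reactants: 3 1,2-bis(benzyloxy)-4-bromo-3-fluorobenzene; 14 (2S,3R)-2-(benzyloxy)-3-[4-(benzyloxy)phenyl]-3-(triethylsilyloxy)propanal
Product: 18 (2R,3R,4R)-3,7,8-tris(benzyloxy)-2-[4-(benzyloxy)phenyl]chroman-4-ol, via aryllithium 15 (not isolated), via lithium alkoxide 16 (not isolated), via caesium lithium dialkoxide 17 (not isolated)
Conditions: 3, t-BuLi (2 equiv), THF, −78 °C; 14, −78 °C; then CsF, DMPU, warm to 70 °C in the same flask; H2O
Reagents that add atoms: none
Why: Br/Li exchange gives the 2-fluoroaryllithium 15, which is kept below the temperature of LiF loss and adds through C4a to the aldehyde carbon of 14 (C4-C4a bond, alkoxide 16); fluoride then takes the triethylsilyl group off the C2 oxygen, and the naked alkoxide O1 of 17 attacks C8a and expels fluoride by a Meisenheimer-type addition-elimination (O1-C8a bond), the expelled fluoride unmasking the next molecule. The closest known reaction types are the 1,2-addition of ortho-haloaryllithiums to α-alkoxy aldehydes and the alkoxide SNAr cyclisation of 3-(2-fluoroaryl)propanols to chromans, telescoped here into a formal [4+2] annulation of the four-atom O1-C2-C3-C4 unit onto a 1,2-dipole. Ring C is the only ring closed, by six-membered ipso attack of O1 on C8a (6-exo-trig with respect to the C8a=C8 bond). C4 is the only new stereocenter and is set by polar Felkin-Anh addition anti to the C3 benzyloxy group under non-chelating conditions (lithium, THF), which gives the 3,4-anti chain that becomes the 3,4-cis (4R) ring, while C2 and C3 cannot epimerise because the C2-O1 bond is never broken and no carbonyl group is present in the basic stage. The step needs regiocontrol on ring A, which bromine at C4a and fluorine at C8a fix by position, whereas the free 3,4-dialkoxybenzyne would accept an oxygen nucleophile at C4a, remote from the C8 oxygen. It also needs O1 to react rather than O4, which is secured because O4 could only close a four-membered ring; in addition C8a has no ortho hydrogen, so no aryne can form in the hot stage, and the two benzyloxy groups stand ortho and meta (not para) to C8a, where they act mainly as inductive acceptors.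

Step 9
Reactants: 18 (2R,3R,4R)-3,7,8-tris(benzyloxy)-2-[4-(benzyloxy)phenyl]chroman-4-ol (two molecules, one as electrophile, one as nucleophile)
Product: 20 (2R,3R,4R)-3,7,8-tris(benzyloxy)-2-[4-(benzyloxy)phenyl]-4-{[(2R,3R,4S)-3,7,8-tris(benzyloxy)-2-[4-(benzyloxy)phenyl]chroman-4-yl]oxy}chromane, via flavan-4-yl cation triflate 19 (not isolated)
Conditions: Tf2O (0.5 equiv), 2,6-di-tert-butyl-4-methylpyridine, 4 Å MS, CH2Cl2, −78 to −40 °C
Reagents that add atoms: none
Why: Dehydrative SN1 etherification that copies the presumed biosynthetic dimerisation: half of 18 is triflated and ionises at once to cation 19 (stabilised by the C7 oxygen and O1), which the 4α-OH of the other half captures from the β face, anti to the 3-benzyloxy and 2-aryl groups (new C4 = S, 3,4-trans), while the nucleophilic unit keeps its C4-O bond (4R, all-cis) and the hindered pyridine keeps the medium non-acidic so that the ether is not re-ionised.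

Step 10
Reactants: 20 octa-O-benzyl ether of the target
Product: 21 (2R,3R,4R)-2-(4-hydroxyphenyl)-4-{[(2R,3R,4S)-3,7,8-trihydroxy-2-(4-hydroxyphenyl)chroman-4-yl]oxy}chromane-3,7,8-triol (CNP0241481.2)
Conditions: H2 (1 atm), Pd(OH)2/C, THF-MeOH, rt, stopped at the calculated uptake
Reagents that add atoms: none
Why: Catalytic hydrogenolysis should cleave the eight unhindered primary benzyl ethers much faster than the two hindered secondary C4-O bonds of the bridge in neutral solvent, and it touches none of the six stereocenters.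

Compound list
1 | 3-fluorocatechol | Oc1cccc(F)c1O | starting material
2 | 1,2-bis(benzyloxy)-3-fluorobenzene | Fc1cccc(OCc2ccccc2)c1OCc1ccccc1 | intermediate
3 | 1,2-bis(benzyloxy)-4-bromo-3-fluorobenzene | Fc1c(Br)ccc(OCc2ccccc2)c1OCc1ccccc1 | intermediate
4 | (S)-4-benzyloxazolidin-2-one | O=C1N[C@@H](Cc2ccccc2)CO1 | starting material
5 | (benzyloxy)acetyl chloride | O=C(Cl)COCc1ccccc1 | starting material
6 | N-lithio-(S)-4-benzyloxazolidin-2-one | [Li]N1[C@@H](Cc2ccccc2)COC1=O | intermediate
7 | (S)-4-benzyl-3-[(benzyloxy)acetyl]oxazolidin-2-one | O=C(COCc1ccccc1)N1[C@@H](Cc2ccccc2)COC1=O | intermediate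
8 | 4-(benzyloxy)benzaldehyde | O=Cc1ccc(OCc2ccccc2)cc1 | starting material
9 | Z dibutylboron enolate of 7 | CCCCB(CCCC)O/C(=C\OCc1ccccc1)N1[C@@H](Cc2ccccc2)COC1=O | intermediate
10 | dibutylboron aldolate of 11 | C(c1ccccc1)Oc1ccc([C@@H](OB(CCCC)CCCC)[C@H](OCc2ccccc2)C(=O)N2[C@@H](Cc3ccccc3)COC2=O)cc1 | intermediate
11 | (S)-4-benzyl-3-{(2S,3R)-2-(benzyloxy)-3-[4-(benzyloxy)phenyl]-3-hydroxypropanoyl}oxazolidin-2-one | C(c1ccccc1)Oc1ccc([C@@H](O)[C@H](OCc2ccccc2)C(=O)N2[C@@H](Cc3ccccc3)COC2=O)cc1 | intermediate
12 | (S)-4-benzyl-3-{(2S,3R)-2-(benzyloxy)-3-[4-(benzyloxy)phenyl]-3-(triethylsilyloxy)propanoyl}oxazolidin-2-one | C(c1ccccc1)Oc1ccc([C@@H](O[Si](CC)(CC)CC)[C@H](OCc2ccccc2)C(=O)N2[C@@H](Cc3ccccc3)COC2=O)cc1 | intermediate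
13 | (2R,3R)-2-(benzyloxy)-3-[4-(benzyloxy)phenyl]-3-(triethylsilyloxy)propan-1-ol | C(c1ccccc1)Oc1ccc([C@@H](O[Si](CC)(CC)CC)[C@H](OCc2ccccc2)CO)cc1 | intermediate
14 | (2S,3R)-2-(benzyloxy)-3-[4-(benzyloxy)phenyl]-3-(triethylsilyloxy)propanal | C(c1ccccc1)Oc1ccc([C@@H](O[Si](CC)(CC)CC)[C@H](OCc2ccccc2)C=O)cc1 | intermediate
15 | 3,4-bis(benzyloxy)-2-fluorophenyllithium | Fc1c([Li])ccc(OCc2ccccc2)c1OCc1ccccc1 | intermediate
16 | lithium (1R,2R,3R)-2-(benzyloxy)-1-[3,4-bis(benzyloxy)-2-fluorophenyl]-3-[4-(benzyloxy)phenyl]-3-(triethylsilyloxy)propan-1-olate | C(c1ccccc1)Oc1ccc([C@@H](O[Si](CC)(CC)CC)[C@H](OCc2ccccc2)[C@H](O[Li])c2ccc(OCc3ccccc3)c(OCc3ccccc3)c2F)cc1 | intermediate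
17 | caesium lithium (1R,2R,3R)-2-(benzyloxy)-1-[3,4-bis(benzyloxy)-2-fluorophenyl]-3-[4-(benzyloxy)phenyl]propane-1,3-diolate (Li on O4, Cs on O1) | C(c1ccccc1)Oc1ccc([C@@H](O[Cs])[C@H](OCc2ccccc2)[C@H](O[Li])c2ccc(OCc3ccccc3)c(OCc3ccccc3)c2F)cc1 | intermediate
18 | (2R,3R,4R)-3,7,8-tris(benzyloxy)-2-[4-(benzyloxy)phenyl]chroman-4-ol (tetra-O-benzylteracacidin, all-cis) | C(c1ccccc1)Oc1ccc([C@H]2Oc3c(ccc(OCc4ccccc4)c3OCc3ccccc3)[C@@H](O)[C@H]2OCc2ccccc2)cc1 | intermediate
19 | (2R,3R)-3,7,8-tris(benzyloxy)-2-[4-(benzyloxy)phenyl]chroman-4-ylium triflate | C(c1ccccc1)Oc1ccc([C@H]2Oc3c(ccc(OCc4ccccc4)c3OCc3ccccc3)[CH+][C@H]2OCc2ccccc2)cc1.[O-]S(=O)(=O)C(F)(F)F | intermediate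
20 | octa-O-benzyl ether of the target, (2R,3R,4R) unit joined through O to the (2R,3R,4S) unit | C(c1ccccc1)Oc1ccc([C@H]2Oc3c(ccc(OCc4ccccc4)c3OCc3ccccc3)[C@@H](O[C@H]3c4ccc(OCc5ccccc5)c(OCc5ccccc5)c4O[C@H](c4ccc(OCc5ccccc5)cc4)[C@@H]3OCc3ccccc3)[C@H]2OCc2ccccc2)cc1 | intermediate
21 | CNP0241481.2, (2R,3R,4R)-2-(4-hydroxyphenyl)-4-{[(2R,3R,4S)-3,7,8-trihydroxy-2-(4-hydroxyphenyl)chroman-4-yl]oxy}chromane-3,7,8-triol | Oc1ccc([C@H]2Oc3c(ccc(O)c3O)[C@@H](O[C@H]3c4ccc(O)c(O)c4O[C@H](c4ccc(O)cc4)[C@@H]3O)[C@H]2O)cc1 | target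

Total step count: 10. Longest linear sequence: 8 (steps 3 to 10). Steps 1 and 2 form the short second branch that joins in step 8.

Steps most likely to fail

Step 8. The displacement of fluoride from the electron-rich ring A may be too slow at temperatures that the dialkoxide tolerates, and the acyclic Felkin-Anh control at C4 may erode. The fallback sets out from 14 and comes back at 18. It makes the two bonds in separate known operations and closes the C-O bond by copper catalysis instead of SNAr.
- Commercial 3-bromocatechol is benzylated (BnBr, K2CO3, DMF) to 1,2-bis(benzyloxy)-3-bromobenzene F1.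
- Iodination para to the unhindered benzyloxy group (NIS, cat. CF3CO2H, MeCN) gives 1,2-bis(benzyloxy)-3-bromo-4-iodobenzene F2.
- Selective I/Mg exchange (i-PrMgCl·LiCl, THF, −40 °C) is followed by transmetalation with ClTi(Oi-Pr)3, which keeps the addition non-chelated. Addition to 14 gives the bromo alcohol (1R,2R,3R)-2-(benzyloxy)-1-[3,4-bis(benzyloxy)-2-bromophenyl]-3-[4-(benzyloxy)phenyl]-3-(triethylsilyloxy)propan-1-ol F3.
- Bu4NF in THF removes the silyl group and gives the bromo diol (1R,2S,3R)-2-(benzyloxy)-1-[3,4-bis(benzyloxy)-2-bromophenyl]-3-[4-(benzyloxy)phenyl]propane-1,3-diol F4.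
- An intramolecular Ullmann-type O-arylation (CuI, 1,10-phenanthroline, Cs2CO3, toluene, 110 °C) closes ring C to 18. The C4 hydroxyl cannot reach C8a.

Step 9. Three processes may compete with the kinetic β-face capture. The cation may lose the C3 proton, the benzyl or ring A carbons may undergo Friedel-Crafts attack, or the new ether may re-ionise and scramble the configuration of the nucleophilic unit. The fallback sets out from 18 and comes back at 20. It separates donor and acceptor.
- One portion of 18 is treated with phenylmethanethiol and catalytic BF3·OEt2 (CH2Cl2, −78 °C). The cation is trapped on the β face as the stable donor (2R,3S,4S)-4-(benzylsulfanyl)-3,7,8-tris(benzyloxy)-2-[4-(benzyloxy)phenyl]chromane F5.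
- F5 is then activated with the thiophilic salt AgBF4 (CH2Cl2, 0 °C) in the presence of a second portion of 18.
- Only the thioether ionises under these conditions, so the 4α-OH of 18 and the product ether stay untouched.

Step 10. The bridge may be over-reduced: its two benzylic C4-O bonds may be cleaved by hydrogenolysis while the slower aliphatic 3-O-benzyl ethers are still being removed. The fallback sets out from 18 and comes back at 21. It moves the hydrogenolysis ahead of the ether formation.
- 18 is debenzylated (H2, Pd(OH)2/C, THF-MeOH) at the monomer stage, where only a less labile benzylic alcohol is at risk. This gives (−)-teracacidin F6.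
- F6 is left to self-condense in dilute aqueous acid (0.1 M HCl, rt), as in the presumed biosynthesis.
- The 4α,4β-ether 21 is separated from other oligomers on Sephadex LH-20.

Further compounds
F1 | step 8 | 1,2-bis(benzyloxy)-3-bromobenzene | Brc1cccc(OCc2ccccc2)c1OCc1ccccc1
F2 | step 8 | 1,2-bis(benzyloxy)-3-bromo-4-iodobenzene | Brc1c(I)ccc(OCc2ccccc2)c1OCc1ccccc1
F3 | step 8 | (1R,2R,3R)-2-(benzyloxy)-1-[3,4-bis(benzyloxy)-2-bromophenyl]-3-[4-(benzyloxy)phenyl]-3-(triethylsilyloxy)propan-1-ol | C(c1ccccc1)Oc1ccc([C@@H](O[Si](CC)(CC)CC)[C@H](OCc2ccccc2)[C@H](O)c2ccc(OCc3ccccc3)c(OCc3ccccc3)c2Br)cc1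
F4 | step 8 | (1R,2S,3R)-2-(benzyloxy)-1-[3,4-bis(benzyloxy)-2-bromophenyl]-3-[4-(benzyloxy)phenyl]propane-1,3-diol | C(c1ccccc1)Oc1ccc([C@@H](O)[C@H](OCc2ccccc2)[C@H](O)c2ccc(OCc3ccccc3)c(OCc3ccccc3)c2Br)cc1
F5 | step 9 | (2R,3S,4S)-4-(benzylsulfanyl)-3,7,8-tris(benzyloxy)-2-[4-(benzyloxy)phenyl]chromane | C(c1ccccc1)Oc1ccc([C@H]2Oc3c(ccc(OCc4ccccc4)c3OCc3ccccc3)[C@H](SCc3ccccc3)[C@H]2OCc2ccccc2)cc1
F6 | step 10 | (−)-teracacidin, (2R,3R,4R)-2-(4-hydroxyphenyl)chromane-3,4,7,8-tetraol | Oc1ccc([C@H]2Oc3c(ccc(O)c3O)[C@@H](O)[C@H]2O)cc1
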